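**Retrosynthetic overview**

1. Locants (germacrane pattern): C4/C5 oxirane carbons (C4 carries CH3), C6 CH–O-senecioate, C7 ring-fusion CH bearing C11(=C13H2), C8 lactone O–CH, C9 CH–OH, C10 CH–CH3, C12 lactone C=O. Enabling feature: the C11(=C13)–C12 acrylate unit on C7 is flanked by two oxygen-bearing ring carbons, C6 and C8, both γ to C12, so the C12 carboxyl can be parked on O6 as a temporary butenolide ring (O6–C6–C7=C11–C12, with C13–Br) and passed on to O8 later.
2. Endgame: desilylation at O9 ⇐ C6 senecioate of the 8,12-lactone ⇐ base-mediated translactonization (O6 → O8) of the 6,12-lactone, with acylation of the released C6–OH in the same flask.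
3. Key disconnection C7–C8: intramolecular CrCl2-mediated allylation of the C8 aldehyde by the 3-(bromomethyl)butenolide closes the ten-membered carbocycle, sets C7 and C8, and unveils the exocyclic C11=C13 methylene by allylic transposition.
4. Bromobutenolide ⇐ α-methylene-γ-butyrolactone (Br2/Et3N) ⇐ Barbier reaction of the C6 epoxy aldehyde with methyl 2-(bromomethyl)acrylate; epoxy aldehyde ⇐ Sharpless epoxidation of the (E)-allylic alcohol ⇐ carboalumination of a terminal alkyne.
5. C10 comes from (R)-citronellal and C9–O from proline-catalysed α-aminoxylation; the rings are formed in the order oxirane (step 7), template γ-lactone (step 9), ten-membered carbocycle (step 13), final 8,12-lactone (step 14).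

Key step: step 13

Remark: the locants of the overview are used throughout; TBS = tert-butyldimethylsilyl, TES = triethylsilyl; the CIP letter at C7 differs between 22, 24/25 and 26 only because the priorities of C6 and C8 change, not the spatial arrangement.

**Route**

Step 1
Reactants: 1 (R)-citronellal
Product: 4 (2R,3R)-3,7-dimethyloct-6-ene-1,2-diol, via α-aminoxy aldehyde 2 (not isolated), via aminoxy alcohol 3 (not isolated)
Conditions: PhNO, L-proline (20 mol %), CHCl3, 4 °C; NaBH4, EtOH, 0 °C; Zn, AcOH, rt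
Reagents that add atoms: nitrosobenzene O=Nc1ccccc1
Why: Proline enamine catalysis (organocatalytic α-aminoxylation) should deliver oxygen to C9 under catalyst control, L-proline giving the (2R) centre next to the pool-derived (3R) methyl centre, after which the labile aldehyde is reduced and the N–O bond is cleaved reductively.

Step 2
Reactants: 4 (2R,3R)-3,7-dimethyloct-6-ene-1,2-diol
Product: 5 (2R,3R)-1,2-bis(TBSO)-3,7-dimethyloct-6-ene
Conditions: TBSOTf, 2,6-lutidine, CH2Cl2, −78 → 0 °C
Reagents that add atoms: tert-butyldimethylsilyl trifluoromethanesulfonate CC(C)(C)[Si](C)(C)OS(=O)(=O)C(F)(F)F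
Why: Exhaustive silylation of a 1,2-diol gives two ethers that should survive steps 3 to 9 and of which the primary one can later be removed selectively.

Step 3
Reactants: 5 (2R,3R)-1,2-bis(TBSO)-3,7-dimethyloct-6-ene
Product: 7 (4R,5R)-5,6-bis(TBSO)-4-methylhexan-1-ol, via aldehyde 6 (not isolated)
Conditions: O3, CH2Cl2/MeOH, −78 °C; NaBH4, −78 → 0 °C
Reagents that add atoms: ozone [O-][O+]=O
Why: Ozonolysis of the only alkene with reductive borohydride work-up should give the primary alcohol at C3 without touching a stereocentre.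

Step 4
Reactants: 7 (4R,5R)-5,6-bis(TBSO)-4-methylhexan-1-ol
Product: 8 (2R,3R)-1,2-bis(TBSO)-6-iodo-3-methylhexane
Conditions: I2, PPh3, imidazole, CH2Cl2, 0 °C → rt
Reagents that add atoms: iodine II
Why: Appel-type iodination of an unhindered primary alcohol.

Step 5
Reactants: 8 (2R,3R)-1,2-bis(TBSO)-6-iodo-3-methylhexane
Product: 9 (6R,7R)-7,8-bis(TBSO)-6-methyloct-1-yne
Conditions: LiC≡CH·H2NCH2CH2NH2, DMSO, 15 °C → rt
Reagents that add atoms: lithium acetylide ethylenediamine complex [Li+].[C-]#C.NCCN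
Why: SN2 alkylation of acetylide by a primary iodide installs C4 and C5 as a terminal alkyne.

Step 6
Reactants: 9 (6R,7R)-7,8-bis(TBSO)-6-methyloct-1-yne
Product: 11 (2E,7R,8R)-8,9-bis(TBSO)-3,7-dimethylnon-2-en-1-ol, via alkenylalane 10 (not isolated)
Conditions: Me3Al, Cp2ZrCl2 (20 mol %), CH2Cl2, 0 °C → rt; n-BuLi, THF, −30 °C; (CH2O)n, −30 °C → rt
Reagents that add atoms: trimethylaluminium C[Al](C)C; paraformaldehyde (as formaldehyde) C=O
Why: Zirconium-catalysed syn carboalumination of the terminal alkyne (Negishi carboalumination) fixes the E geometry of the C4=C5 bond, and the alanate is trapped by formaldehyde with retention to give the allylic alcohol.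

Step 7
Reactants: 11 (2E,7R,8R)-8,9-bis(TBSO)-3,7-dimethylnon-2-en-1-ol
Product: 12 [(2R,3R)-3-[(4R,5R)-5,6-bis(TBSO)-4-methylhexyl]-3-methyloxiran-2-yl]methanol
Conditions: Ti(OiPr)4 (10 mol %), D-(−)-diethyl tartrate (12 mol %), t-BuOOH, 4 Å MS, CH2Cl2, −20 °C
Reagents that add atoms: tert-butyl hydroperoxide CC(C)(C)OO
Why: Sharpless asymmetric epoxidation of an (E)-trisubstituted primary allylic alcohol, in which the D-(−)-tartrate ligand should direct oxygen to the face that gives the (2R,3R) epoxide (C5 R, C4 R) under reagent control.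

Step 8
Reactants: 12 [(2R,3R)-3-[(4R,5R)-5,6-bis(TBSO)-4-methylhexyl]-3-methyloxiran-2-yl]methanol
Product: 13 (2S,3R)-3-[(4R,5R)-5,6-bis(TBSO)-4-methylhexyl]-3-methyloxirane-2-carbaldehyde
Conditions: Dess–Martin periodinane, NaHCO3, CH2Cl2, 0 °C → rt
Reagents that add atoms: none
Why: Buffered Dess–Martin oxidation should give the epoxy aldehyde without epimerization or epoxide opening.

Step 9
Reactants: 13 (2S,3R)-3-[(4R,5R)-5,6-bis(TBSO)-4-methylhexyl]-3-methyloxirane-2-carbaldehyde; 14 methyl 2-(bromomethyl)acrylate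
Product: 16 (5R)-5-[(2R,3R)-3-[(4R,5R)-5,6-bis(TBSO)-4-methylhexyl]-3-methyloxiran-2-yl]-3-methylideneoxolan-2-one, via hydroxy ester 15 (not isolated)
Conditions: Zn dust, THF/sat. aq. NH4Cl, 0 °C → rt; PPTS (cat.), CH2Cl2, rt
Reagents that add atoms: none
Why: Barbier-type 2-(alkoxycarbonyl)allylation of the aldehyde followed by lactonization builds the template γ-lactone, the C6 centre being set by Felkin–Anh addition anti to the epoxide C–O bond under non-chelating aqueous conditions (anti, erythro epoxy alcohol).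

Step 10
Reactants: 16 bis-silylated α-methylene lactone
Product: 17 (5R)-5-[(2R,3R)-3-[(4R,5R)-5-(TBSO)-6-hydroxy-4-methylhexyl]-3-methyloxiran-2-yl]-3-methylideneoxolan-2-one
Conditions: HF·pyridine, pyridine, THF, 0 °C
Reagents that add atoms: none
Why: Buffered fluoride cleaves the primary silyl ether faster than the hindered secondary one (steric discrimination) and should spare epoxide and lactone.

Step 11
Reactants: 17 primary alcohol with α-methylene lactone
Product: 19 (5R)-3-(bromomethyl)-5-[(2R,3R)-3-[(4R,5R)-5-(TBSO)-6-hydroxy-4-methylhexyl]-3-methyloxiran-2-yl]furan-2(5H)-one, via dibromide 18 (not isolated)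
Conditions: Br2, NaHCO3, CH2Cl2, −78 → −20 °C; Et3N (1.1 equiv), 0 °C
Reagents that add atoms: bromine BrBr
Why: Bromine addition to the exocyclic alkene and E2 dehydrobromination into the ring (bromination–dehydrobromination of an α-methylene lactone) should give the conjugated 3-(bromomethyl)butenolide with C6 untouched.

Step 12
Reactants: 19 bromomethyl butenolide alcohol
Product: 20 (2R,3R)-6-[(2R,3R)-3-[(2R)-4-(bromomethyl)-5-oxo-2,5-dihydrofuran-2-yl]-2-methyloxiran-2-yl]-2-(TBSO)-3-methylhexanal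
Conditions: Dess–Martin periodinane, NaHCO3, CH2Cl2, 0 °C
Reagents that add atoms: none
Why: Neutral Dess–Martin oxidation of the primary alcohol should leave the allylic bromide, the epoxide and the C9 configuration of the α-silyloxy aldehyde intact.

Step 13
Reactants: 20 bromomethyl butenolide aldehyde
Product: 22 (4R,5R,6R,7S,8S,9R,10R)-9-(TBSO)-4,5-epoxy-8-hydroxygermacr-11(13)-en-12,6-olide, via allylchromium species 21 (not isolated)
Conditions: CrCl2 (8 equiv), THF, rt, slow addition of 20 (final concentration 2 mM); aq. NH4Cl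
Reagents that add atoms: none
Why: CrCl2 reduces the allylic C13–Br bond of 20 in two one-electron steps to the σ-allyl trivalent chromium species 21, which adds to the C8 aldehyde through C7 in a six-membered chair transition state with allylic transposition; the closest known reaction type is the Nozaki–Hiyama–Kishi allylation, as used for macrocyclization to ten-membered germacranolide rings and, intermolecularly, with 3-(bromomethyl)butenolides. The ten-membered carbocycle closes in a 10-exo-trig mode at the aldehyde carbon (C7–C8 bond), while the five-membered lactone in 22 is the pre-formed template and is not closed here. C7 is controlled by the butenolide ring, because the aldehyde should add to the face anti to the C5 substituent on the adjacent C6 stereocentre, giving the 6,7-trans arrangement. C8 is controlled relative to C7 by the chair, because the ring locks C6 trans to the CH2–Cr carbon (an E-type γ-substituted allyl), so C6 and the aldehyde substituent C9 both sit equatorial and the 7,8-anti adduct forms, and Felkin–Anh addition anti to the C9 silyloxy group calls for the same aldehyde face, so the three elements are matched. The step needs γ- over α-attack (secured by the closed transition state), cyclization over oligomerization (high dilution and slow addition), and a persistent allyl metal (the lactone C6–O bond lies in the nodal plane of the allyl π system, so vinylogous β-elimination of the carboxylate is stereoelectronically blocked, unlike in an open-chain 4-oxygenated allyl bromide).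

Step 14
Reactants: 22 6,12-lactone with free C8–OH; 23 3-methylbut-2-enoic anhydride
Product: 25 (4R,5R,6R,7R,8S,9R,10R)-9-(TBSO)-4,5-epoxy-6-[(3-methylbut-2-enoyl)oxy]germacr-11(13)-en-12,8-olide, via 8,12-lactone alcohol 24 (not isolated)
Conditions: DBU (0.2 equiv), CH2Cl2, rt; then 23, DMAP (0.2 equiv), iPr2NEt, 0 °C → rt
Reagents that add atoms: none
Why: Base-catalysed translactonization (intramolecular transesterification through a bicyclic tetrahedral intermediate, possible because O6 and O8 are both γ to C12) should equilibrate 22 with 24, whose less hindered C6 hydroxyl is expected to be acylated (DMAP acyl transfer) faster than the C8 hydroxyl of 22 that is flanked by the C9 silyl ether, so that the equilibrium is drained toward 25 without involving any stereocentre.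

Step 15
Reactants: 25 silyl-protected 6-senecioate 8,12-lactone
Product: 26 (4R,5R,6R,7S,8S,9R,10R)-4,5-epoxy-9-hydroxy-6-[(3-methylbut-2-enoyl)oxy]germacr-11(13)-en-12,8-olide (CNP0119422.1)
Conditions: HF·pyridine, pyridine, THF, 0 °C → rt
Reagents that add atoms: none
Why: Buffered fluoride cleavage of the secondary silyl ether should spare the epoxide, both esters and the exocyclic alkene.

**Compound list**

1 | (R)-citronellal, (3R)-3,7-dimethyloct-6-enal | O=CC[C@H](C)CCC=C(C)C | starting material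
2 | (2R,3R)-3,7-dimethyl-2-[(phenylamino)oxy]oct-6-enal | O=C[C@H](ONc1ccccc1)[C@H](C)CCC=C(C)C | intermediate (not isolated)
3 | (2R,3R)-3,7-dimethyl-2-[(phenylamino)oxy]oct-6-en-1-ol | OC[C@H](ONc1ccccc1)[C@H](C)CCC=C(C)C | intermediate (not isolated)
4 | (2R,3R)-3,7-dimethyloct-6-ene-1,2-diol | OC[C@H](O)[C@H](C)CCC=C(C)C | intermediate
5 | (2R,3R)-1,2-bis(TBSO)-3,7-dimethyloct-6-ene | CC(C)(C)[Si](C)(C)OC[C@H](O[Si](C)(C)C(C)(C)C)[C@H](C)CCC=C(C)C | intermediate
6 | (4R,5R)-5,6-bis(TBSO)-4-methylhexanal | CC(C)(C)[Si](C)(C)OC[C@H](O[Si](C)(C)C(C)(C)C)[C@H](C)CCC=O | intermediate (not isolated)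
7 | (4R,5R)-5,6-bis(TBSO)-4-methylhexan-1-ol | CC(C)(C)[Si](C)(C)OC[C@H](O[Si](C)(C)C(C)(C)C)[C@H](C)CCCO | intermediate
8 | (2R,3R)-1,2-bis(TBSO)-6-iodo-3-methylhexane | CC(C)(C)[Si](C)(C)OC[C@H](O[Si](C)(C)C(C)(C)C)[C@H](C)CCCI | intermediate
9 | (6R,7R)-7,8-bis(TBSO)-6-methyloct-1-yne | CC(C)(C)[Si](C)(C)OC[C@H](O[Si](C)(C)C(C)(C)C)[C@H](C)CCCC#C | intermediate
10 | [(1E,6R,7R)-7,8-bis(TBSO)-2,6-dimethyloct-1-en-1-yl]dimethylalumane | CC(C)(C)[Si](C)(C)OC[C@H](O[Si](C)(C)C(C)(C)C)[C@H](C)CCC/C(C)=C/[Al](C)C | intermediate (not isolated)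
11 | (2E,7R,8R)-8,9-bis(TBSO)-3,7-dimethylnon-2-en-1-ol | CC(C)(C)[Si](C)(C)OC[C@H](O[Si](C)(C)C(C)(C)C)[C@H](C)CCC/C(C)=C/CO | intermediate
12 | [(2R,3R)-3-[(4R,5R)-5,6-bis(TBSO)-4-methylhexyl]-3-methyloxiran-2-yl]methanol | CC(C)(C)[Si](C)(C)OC[C@H](O[Si](C)(C)C(C)(C)C)[C@H](C)CCC[C@@]1(C)O[C@@H]1CO | intermediate
13 | (2S,3R)-3-[(4R,5R)-5,6-bis(TBSO)-4-methylhexyl]-3-methyloxirane-2-carbaldehyde | CC(C)(C)[Si](C)(C)OC[C@H](O[Si](C)(C)C(C)(C)C)[C@H](C)CCC[C@@]1(C)O[C@@H]1C=O | intermediate
14 | methyl 2-(bromomethyl)acrylate | C=C(CBr)C(=O)OC | starting material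
15 | methyl (4R)-4-[(2R,3R)-3-[(4R,5R)-5,6-bis(TBSO)-4-methylhexyl]-3-methyloxiran-2-yl]-4-hydroxy-2-methylidenebutanoate | CC(C)(C)[Si](C)(C)OC[C@H](O[Si](C)(C)C(C)(C)C)[C@H](C)CCC[C@@]1(C)O[C@@H]1[C@H](O)CC(=C)C(=O)OC | intermediate (not isolated)
16 | (5R)-5-[(2R,3R)-3-[(4R,5R)-5,6-bis(TBSO)-4-methylhexyl]-3-methyloxiran-2-yl]-3-methylideneoxolan-2-one | CC(C)(C)[Si](C)(C)OC[C@H](O[Si](C)(C)C(C)(C)C)[C@H](C)CCC[C@@]1(C)O[C@@H]1[C@@H]2OC(=O)C(=C)C2 | intermediate
17 | (5R)-5-[(2R,3R)-3-[(4R,5R)-5-(TBSO)-6-hydroxy-4-methylhexyl]-3-methyloxiran-2-yl]-3-methylideneoxolan-2-one | OC[C@H](O[Si](C)(C)C(C)(C)C)[C@H](C)CCC[C@@]1(C)O[C@@H]1[C@@H]2OC(=O)C(=C)C2 | intermediate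
18 | (5R)-3-bromo-3-(bromomethyl)-5-[(2R,3R)-3-[(4R,5R)-5-(TBSO)-6-hydroxy-4-methylhexyl]-3-methyloxiran-2-yl]oxolan-2-one (mixture at the brominated ring carbon) | OC[C@H](O[Si](C)(C)C(C)(C)C)[C@H](C)CCC[C@@]1(C)O[C@@H]1[C@@H]2OC(=O)C(Br)(CBr)C2 | intermediate (not isolated)
19 | (5R)-3-(bromomethyl)-5-[(2R,3R)-3-[(4R,5R)-5-(TBSO)-6-hydroxy-4-methylhexyl]-3-methyloxiran-2-yl]furan-2(5H)-one | OC[C@H](O[Si](C)(C)C(C)(C)C)[C@H](C)CCC[C@@]1(C)O[C@@H]1[C@@H]2OC(=O)C(CBr)=C2 | intermediate
20 | (2R,3R)-6-[(2R,3R)-3-[(2R)-4-(bromomethyl)-5-oxo-2,5-dihydrofuran-2-yl]-2-methyloxiran-2-yl]-2-(TBSO)-3-methylhexanal | O=C[C@H](O[Si](C)(C)C(C)(C)C)[C@H](C)CCC[C@@]1(C)O[C@@H]1[C@@H]2OC(=O)C(CBr)=C2 | intermediate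
21 | σ-allyl dichlorochromium species of 20 (Cr on the former CH2Br carbon) | O=C[C@H](O[Si](C)(C)C(C)(C)C)[C@H](C)CCC[C@@]1(C)O[C@@H]1[C@@H]2OC(=O)C(C[Cr](Cl)Cl)=C2 | intermediate (not isolated)
22 | (4R,5R,6R,7S,8S,9R,10R)-9-(TBSO)-4,5-epoxy-8-hydroxygermacr-11(13)-en-12,6-olide (ten-membered ring, trans-fused 6,12-lactone, free C8–OH) | C=C1C(=O)O[C@@H]2[C@@H]1[C@H](O)[C@H](O[Si](C)(C)C(C)(C)C)[C@H](C)CCC[C@@]3(C)O[C@H]23 | intermediate
23 | 3-methylbut-2-enoic (senecioic) anhydride | CC(C)=CC(=O)OC(=O)C=C(C)C | starting material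
24 | (4R,5R,6R,7R,8S,9R,10R)-9-(TBSO)-4,5-epoxy-6-hydroxygermacr-11(13)-en-12,8-olide | C=C1C(=O)O[C@@H]2[C@H](O[Si](C)(C)C(C)(C)C)[C@H](C)CCC[C@@]3(C)O[C@@H]3[C@H](O)[C@@H]12 | intermediate (not isolated)
25 | (4R,5R,6R,7R,8S,9R,10R)-9-(TBSO)-4,5-epoxy-6-[(3-methylbut-2-enoyl)oxy]germacr-11(13)-en-12,8-olide | C=C1C(=O)O[C@@H]2[C@H](O[Si](C)(C)C(C)(C)C)[C@H](C)CCC[C@@]3(C)O[C@@H]3[C@H](OC(=O)C=C(C)C)[C@@H]12 | intermediate
26 | (4R,5R,6R,7S,8S,9R,10R)-4,5-epoxy-9-hydroxy-6-[(3-methylbut-2-enoyl)oxy]germacr-11(13)-en-12,8-olide, CNP0119422.1 | C=C1C(=O)O[C@@H]2[C@H](O)[C@H](C)CCC[C@@]3(C)O[C@@H]3[C@H](OC(=O)C=C(C)C)[C@@H]12 | target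

**Step count and risks**

Total step count: 15. Longest linear sequence: 15 steps (from 1).

Steps most likely to fail:

1. Step 13. Intermolecular coupling, oligomerization or reductive homocoupling of the allyl bromide may outrun ring closure, and ring strain may force addition to the butenolide face syn to C5 (loss of facial selectivity). Fallback: the allyl nucleophile would be isolated instead of being generated by reduction. Setting out from 19, B2pin2 with the zerovalent palladium catalyst Pd2(dba)3 (THF, 50 °C) should give the primary allylboronate alcohol F1. Dess–Martin oxidation gives the allylboronate aldehyde F2, which is heated at high dilution (toluene, 90 °C) so that the ring closes by intramolecular allylboration through the same chair to the pinacol borate ester of the macrocycle F3. Aqueous NaHCO3 work-up cleaves the borate and the route is rejoined at 22.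

2. Step 14. The lactone equilibrium may rest on the 6,12 side with competing acylation at O8, the silyl group may migrate from O9 to O8, or the base may move the exocyclic double bond into the ring. Fallback: the acyl shift would be made irreversible stepwise with standard operations. Setting out from 22, TESOTf/2,6-lutidine gives the 8-O-triethylsilyl ether F4. LiOH (THF/H2O, 0 °C) opens the lactone to the lithium carboxylate F5, which is alkylated without acidification (MeI, DMF) to the hydroxy methyl ester F6. Acylation of the only free hydroxyl with 23/DMAP gives the C6 senecioate methyl ester F7. Selective removal of the triethylsilyl group (PPTS, MeOH, 0 °C) gives the 8-hydroxy ester F8, which closes the 8,12-lactone with loss of methanol (cat. PPTS, toluene, 50 °C if needed), and the route is rejoined at 25.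

3. Step 11. Elimination may go toward the exocyclic bromomethylene isomer, HBr may open the oxirane, or the base may epimerize C6 through the 2-oxyfuran. Fallback: the double bond would first be moved into the ring and bromine introduced by radical substitution. Setting out from 17, RhCl3·3H2O (cat., EtOH, 70 °C), a known isomerization of α-methylene-γ-butyrolactones, gives the endocyclic α-methylbutenolide F9. Wohl–Ziegler bromination of its allylic methyl group (NBS, AIBN, PhCF3, 80 °C) rejoins the route at 19.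

Further compounds

F1 | step 13 | (5R)-5-[(2R,3R)-3-[(4R,5R)-5-(TBSO)-6-hydroxy-4-methylhexyl]-3-methyloxiran-2-yl]-3-[(4,4,5,5-tetramethyl-1,3,2-dioxaborolan-2-yl)methyl]furan-2(5H)-one | OC[C@H](O[Si](C)(C)C(C)(C)C)[C@H](C)CCC[C@@]1(C)O[C@@H]1[C@@H]2OC(=O)C(CB3OC(C)(C)C(C)(C)O3)=C2
F2 | step 13 | aldehyde corresponding to F1 (C8 aldehyde, allyl pinacolboronate) | O=C[C@H](O[Si](C)(C)C(C)(C)C)[C@H](C)CCC[C@@]1(C)O[C@@H]1[C@@H]2OC(=O)C(CB3OC(C)(C)C(C)(C)O3)=C2
F3 | step 13 | 8-O-pinacol borate ester of 22 | C=C1C(=O)O[C@@H]2[C@@H]1[C@H](OB4OC(C)(C)C(C)(C)O4)[C@H](O[Si](C)(C)C(C)(C)C)[C@H](C)CCC[C@@]3(C)O[C@H]23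
F4 | step 14 | 8-O-triethylsilyl ether of 22 | C=C1C(=O)O[C@@H]2[C@@H]1[C@H](O[Si](CC)(CC)CC)[C@H](O[Si](C)(C)C(C)(C)C)[C@H](C)CCC[C@@]3(C)O[C@H]23
F5 | step 14 | lithium carboxylate of the seco acid of F4 (acrylate on C7, free C6–OH, 8-OTES, 9-OTBS) | C=C(C(=O)[O-])[C@@H]1[C@@H](O)[C@H]2O[C@]2(C)CCC[C@@H](C)[C@@H](O[Si](C)(C)C(C)(C)C)[C@H]1O[Si](CC)(CC)CC.[Li+]
F6 | step 14 | methyl ester of the seco acid (free C6–OH, 8-OTES, 9-OTBS) | C=C(C(=O)OC)[C@@H]1[C@@H](O)[C@H]2O[C@]2(C)CCC[C@@H](C)[C@@H](O[Si](C)(C)C(C)(C)C)[C@H]1O[Si](CC)(CC)CC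
F7 | step 14 | C6 senecioate of F6 | C=C(C(=O)OC)[C@@H]1[C@@H](OC(=O)C=C(C)C)[C@H]2O[C@]2(C)CCC[C@@H](C)[C@@H](O[Si](C)(C)C(C)(C)C)[C@H]1O[Si](CC)(CC)CC
F8 | step 14 | 8-hydroxy ester from F7 after removal of the triethylsilyl group | C=C(C(=O)OC)[C@@H]1[C@@H](OC(=O)C=C(C)C)[C@H]2O[C@]2(C)CCC[C@@H](C)[C@@H](O[Si](C)(C)C(C)(C)C)[C@H]1O
F9 | step 11 | (5R)-5-[(2R,3R)-3-[(4R,5R)-5-(TBSO)-6-hydroxy-4-methylhexyl]-3-methyloxiran-2-yl]-3-methylfuran-2(5H)-one | OC[C@H](O[Si](C)(C)C(C)(C)C)[C@H](C)CCC[C@@]1(C)O[C@@H]1[C@@H]2OC(=O)C(C)=C2
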